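**Retrosynthetic overview**
1. Curlignan is the 2,3-trans (2S,3R) dihydrobenzofuran. The phenol is unmasked last from a benzyl ether, and the C3 CH2OH is traced back to a C3 formyl group (epimerisable, trans by equilibration) and from there to a C3 vinyl group.
2. Key disconnection: the dihydrofuran ring is opened at O1–C7a and at C2–C3. This gives O-benzylvanillin (C2 and O1) and an (E)-γ-aryl allylboronate (C3, C3a, C7a); forward, a catalytic asymmetric allylboration and an alkoxide SNAr in the same flask make both bonds.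
3. Enabling feature: the C5 methyl ester lies para to C7a on the benzo ring, so a C7a–F bond is activated for displacement by the C2 oxygen. C3 carries a single one-carbon substituent, so C3 can be the γ-carbon of an allylboron reagent whose vinyl group is later cut down to CH2OH.
4. The allylboronate comes from methyl 4-fluoro-3-methoxybenzoate by C–H borylation ortho to fluorine, vinylation and cross-metathesis with allyl-Bpin.
5. Ring order: both benzene rings are purchased; the dihydrofuran ring is the only ring formed (step 4).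

Key step: step 4

Remark: benzofuran numbering (O1, C2, C3, C3a, C4–C7, C7a) is used throughout. The facial sense of (S)-TRIP is assumed by analogy with the behaviour of this catalyst family with aryl aldehydes ((R)-catalyst, Re face).

**Step 1**
Reactants: 1 methyl 4-fluoro-3-methoxybenzoate
Product: 2 methyl 4-fluoro-3-methoxy-5-(4,4,5,5-tetramethyl-1,3,2-dioxaborolan-2-yl)benzoate
Conditions: [Ir(OMe)(cod)]2 (1.5 mol%), dtbpy (3 mol%), B2pin2 (1.0 equiv), THF, 60 °C
Reagents that add atoms: bis(pinacolato)diboron, CC1(C)OB(OC1(C)C)B1OC(C)(C)C(C)(C)O1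
Why: Sterically governed Ir-catalysed C–H borylation should take the only C–H without a large ortho neighbour (C5, between fluorine and hydrogen; the other two are ortho to the ester), and C–H bonds ortho to fluorine are also electronically preferred.

**Step 2**
Reactants: 2 methyl 4-fluoro-3-methoxy-5-(pinacolboryl)benzoate
Product: 3 methyl 3-ethenyl-4-fluoro-5-methoxybenzoate
Conditions: vinyl bromide (1 M in THF, 2 equiv), Pd(dppf)Cl2 (3 mol%), K3PO4 (2 equiv), THF/H2O, 50 °C, sealed vessel
Reagents that add atoms: vinyl bromide, C=CBr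
Why: Suzuki–Miyaura coupling; the aryl C–F bond and the ester are inert to Pd(0)/phosphate, and fast oxidative addition of vinyl bromide should keep protodeboronation of the ortho-fluoro arylboronate in check.

**Step 3**
Reactants: 3 methyl 3-ethenyl-4-fluoro-5-methoxybenzoate
Product: 4 methyl 4-fluoro-3-methoxy-5-[(E)-3-(4,4,5,5-tetramethyl-1,3,2-dioxaborolan-2-yl)prop-1-en-1-yl]benzoate
Conditions: allyl-Bpin (2.5 equiv), Hoveyda–Grubbs II (5 mol%), CH2Cl2, 40 °C; short silica plug
Reagents that add atoms: allylboronic acid pinacol ester, C=CCB1OC(C)(C)C(C)(C)O1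
Why: Olefin cross-metathesis of a styrene with allyl-Bpin should give the conjugated E-cinnamyl boronate under thermodynamic control while ethylene escapes.

**Step 4**
Reactants: 4 methyl 4-fluoro-3-methoxy-5-[(E)-3-(pinacolboryl)prop-1-en-1-yl]benzoate (1.1 equiv), 5 4-(benzyloxy)-3-methoxybenzaldehyde
Product: 8 methyl (2S,3R)-2-[4-(benzyloxy)-3-methoxyphenyl]-3-ethenyl-7-methoxy-2,3-dihydro-1-benzofuran-5-carboxylate (2,3-cis), via O-boryl anti-homoallylic adduct 6 (not isolated), via potassium alkoxide 7 (not isolated)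
Conditions: (S)-TRIP (5 mol%), 4 Å MS, toluene, −30 → 0 °C; then THF, KOMe (2 equiv), 0 °C → rt, same flask
Reagents that add atoms: none
Why: The chiral phosphoric acid activates the boronate, and the γ-carbon of 4 adds to the aldehyde through a closed chair six-membered transition state (phosphoric-acid-catalysed allylboration of aryl aldehydes is the closest known reaction type), forming the C2–C3 bond and the O-boryl adduct 6. Methoxide then exchanges at boron to release alkoxide 7, which attacks the fluorine-bearing arene carbon (C7a of the product) and expels fluoride through a Meisenheimer complex stabilised by the para ester (intramolecular SNAr O-arylation); this forms the O1–C7a bond and closes the dihydrofuran ring by ipso attack, 5-exo with respect to the C7a–C7 π bond. C2 is set by the catalyst: (S)-TRIP should direct addition to the Si face of the aldehyde and give the (S)-carbinol, which enters the ring unchanged because oxygen, not carbon, is the reacting atom in the SNAr event. C3 is set relative to C2 by the E-olefin geometry, which places the aryl group equatorial in the chair and gives the anti adduct, hence the 2,3-cis ring at this stage (corrected at the epimerisable aldehyde in step 6). The step needs enantiofacial control (catalyst), anti selectivity (olefin geometry and closed transition state) and chemoselectivity in the base-triggered half: there is only one C–F bond, five-membered ring closure should outrun intermolecular attack of methoxide on that carbon, and methoxide exchange at the C5 methyl ester is degenerate. Allylation is irreversible, so C2 cannot be scrambled by retro-addition while the alkoxide waits to cyclise.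

**Step 5**
Reactants: 8 methyl (2S,3R)-2-[4-(benzyloxy)-3-methoxyphenyl]-3-ethenyl-7-methoxy-2,3-dihydro-1-benzofuran-5-carboxylate
Product: 9 methyl (2S,3R)-2-[4-(benzyloxy)-3-methoxyphenyl]-3-formyl-7-methoxy-2,3-dihydro-1-benzofuran-5-carboxylate (2,3-cis)
Conditions: OsO4 (2 mol%), NaIO4 (4 equiv), 2,6-lutidine (2 equiv), 1,4-dioxane/H2O 3:1, rt; used crude
Reagents that add atoms: osmium tetroxide (catalytic), O=[Os](=O)(=O)=O; sodium periodate, [Na+].[O-]I(=O)(=O)=O
Why: Lemieux–Johnson cleavage of the only alkene should give the aldehyde, with lutidine suppressing over-oxidation; benzyl ether, esters and arenes are inert.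

**Step 6**
Reactants: 9 methyl (2S,3R)-2-[4-(benzyloxy)-3-methoxyphenyl]-3-formyl-7-methoxy-2,3-dihydro-1-benzofuran-5-carboxylate
Product: 11 methyl (2S,3R)-2-[4-(benzyloxy)-3-methoxyphenyl]-3-(hydroxymethyl)-7-methoxy-2,3-dihydro-1-benzofuran-5-carboxylate (2,3-trans), via trans-aldehyde 10 (not isolated)
Conditions: DBU (0.3 equiv), CH2Cl2, rt; then MeOH, NaBH4 (1.5 equiv), 0 °C
Reagents that add atoms: none
Why: Base-mediated epimerisation of the α-aryl aldehyde through its enolate should settle C3 in the thermodynamically preferred 2,3-trans arrangement with C2 untouched (β-elimination of the ring oxygen is disfavoured because the C2–O bond lies near the nodal plane of the ring enolate), and NaBH4 then reduces the aldehyde but not the aryl methyl ester.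

**Step 7**
Reactants: 11 methyl (2S,3R)-2-[4-(benzyloxy)-3-methoxyphenyl]-3-(hydroxymethyl)-7-methoxy-2,3-dihydro-1-benzofuran-5-carboxylate
Product: 12 curlignan
Conditions: H2 (1 atm), 10% Pd/C, EtOAc, rt
Reagents that add atoms: none
Why: Hydrogenolysis of the aryl benzyl ether should be much faster than cleavage of the cyclic benzylic C2–O bond under neutral conditions; esters, aryl methyl ethers and the primary alcohol are inert.

**Compound list**
1 | methyl 4-fluoro-3-methoxybenzoate | COC(=O)c1ccc(F)c(OC)c1 | starting material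
2 | methyl 4-fluoro-3-methoxy-5-(4,4,5,5-tetramethyl-1,3,2-dioxaborolan-2-yl)benzoate | COC(=O)c1cc(OC)c(F)c(c1)B1OC(C)(C)C(C)(C)O1 | intermediate
3 | methyl 3-ethenyl-4-fluoro-5-methoxybenzoate | COC(=O)c1cc(OC)c(F)c(C=C)c1 | intermediate
4 | methyl 4-fluoro-3-methoxy-5-[(E)-3-(4,4,5,5-tetramethyl-1,3,2-dioxaborolan-2-yl)prop-1-en-1-yl]benzoate | COC(=O)c1cc(OC)c(F)c(/C=C/CB2OC(C)(C)C(C)(C)O2)c1 | intermediate
5 | 4-(benzyloxy)-3-methoxybenzaldehyde | O=Cc1ccc(OCc2ccccc2)c(OC)c1 | starting material
6 | methyl 3-[(1S,2R)-1-[4-(benzyloxy)-3-methoxyphenyl]-1-[(4,4,5,5-tetramethyl-1,3,2-dioxaborolan-2-yl)oxy]but-3-en-2-yl]-4-fluoro-5-methoxybenzoate | COC(=O)c1cc(OC)c(F)c(c1)[C@@H](C=C)[C@@H](c1ccc(OCc2ccccc2)c(OC)c1)OB1OC(C)(C)C(C)(C)O1 | intermediate (not isolated)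
7 | potassium (1S,2R)-1-[4-(benzyloxy)-3-methoxyphenyl]-2-[2-fluoro-3-methoxy-5-(methoxycarbonyl)phenyl]but-3-en-1-olate | COC(=O)c1cc(OC)c(F)c(c1)[C@@H](C=C)[C@@H](c1ccc(OCc2ccccc2)c(OC)c1)[O-].[K+] | intermediate (not isolated)
8 | methyl (2S,3R)-2-[4-(benzyloxy)-3-methoxyphenyl]-3-ethenyl-7-methoxy-2,3-dihydro-1-benzofuran-5-carboxylate (2,3-cis) | COC(=O)c1cc(OC)c2c(c1)[C@@H](C=C)[C@@H](c1ccc(OCc3ccccc3)c(OC)c1)O2 | intermediate
9 | methyl (2S,3R)-2-[4-(benzyloxy)-3-methoxyphenyl]-3-formyl-7-methoxy-2,3-dihydro-1-benzofuran-5-carboxylate (2,3-cis) | COC(=O)c1cc(OC)c2c(c1)[C@@H](C=O)[C@@H](c1ccc(OCc3ccccc3)c(OC)c1)O2 | intermediate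
10 | methyl (2S,3S)-2-[4-(benzyloxy)-3-methoxyphenyl]-3-formyl-7-methoxy-2,3-dihydro-1-benzofuran-5-carboxylate (2,3-trans) | COC(=O)c1cc(OC)c2c(c1)[C@H](C=O)[C@@H](c1ccc(OCc3ccccc3)c(OC)c1)O2 | intermediate (not isolated)
11 | methyl (2S,3R)-2-[4-(benzyloxy)-3-methoxyphenyl]-3-(hydroxymethyl)-7-methoxy-2,3-dihydro-1-benzofuran-5-carboxylate (2,3-trans) | COC(=O)c1cc(OC)c2c(c1)[C@H](CO)[C@@H](c1ccc(OCc3ccccc3)c(OC)c1)O2 | intermediate
12 | curlignan, methyl (2S,3R)-2-(4-hydroxy-3-methoxyphenyl)-3-(hydroxymethyl)-7-methoxy-2,3-dihydro-1-benzofuran-5-carboxylate | COC(=O)c1cc(OC)c2c(c1)[C@H](CO)[C@@H](c1ccc(O)c(OC)c1)O2 | target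

**Step count**
Total steps: 7. Longest linear sequence: 7 (1 → 12).

**Steps most likely to fail**

Step 4. The γ-aryl boronate is a sluggish allyl donor, so uncatalysed background addition may erode enantiofacial control at the temperature needed. Slow release of the boron-bound alkoxide may also let methoxide attack the C–F carbon intermolecularly. The fallback is an auxiliary-controlled aldol with stepwise ring closure; it sets out from 2 and comes back at 11, bypassing steps 3–6.
- Pd-catalysed coupling of 2 with tert-butyl bromoacetate (Pd(OAc)2, P(1-naphthyl)3, K3PO4, THF/H2O) would give tert-butyl 2-[2-fluoro-3-methoxy-5-(methoxycarbonyl)phenyl]acetate F1.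
- TFA in CH2Cl2 would give the arylacetic acid F2.
- Pivaloyl chloride/Et3N and then the lithium salt of (S)-4-benzyloxazolidin-2-one would give the N-acyl oxazolidinone F3.
- Bu2BOTf/iPr2NEt in CH2Cl2 and then 5 at −78 → 0 °C would give the syn aldol adduct F4. Both centres are set by the auxiliary through the Z-boron enolate and a chair transition state, and the syn aldol maps onto the 2,3-trans ring.
- NaBH4 in THF/H2O would remove the auxiliary reductively, sparing the aryl methyl ester, to give the diol F5.
- TrCl/pyridine would protect the primary hydroxyl as the trityl ether F6. This is needed because the primary alkoxide could otherwise also close a five-membered ring onto the C–F carbon.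
- NaH in THF/DMF would close the ring by SNAr to the trityl-protected dihydrobenzofuran F7.
- Catalytic TsOH in MeOH/CH2Cl2 would remove the trityl group and give 11.

Step 6. Equilibration at C3 may stay incomplete, or the enolate may be diverted into β-elimination of the ring oxygen or into aerobic oxidation. The fallback corrects the ring geometry at C2 by acid instead of at C3 by base; it sets out from 4 and 5 and comes back at 11.
- Step 4 run with (R)-TRIP would give, through the mirror-image O-boryl adduct F8 and the mirror-image potassium alkoxide F9, the enantiomeric cis vinyl dihydrobenzofuran F10.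
- Oxidative cleavage as in step 5 would give the cis aldehyde F11.
- NaBH4/MeOH without prior epimerisation would give the cis alcohol F12 (2R,3R), whose C3 already has the configuration of the target.
- Catalytic BF3·OEt2 in CH2Cl2 at 0 °C would ionise the C2–O bond to the p-alkoxybenzylic cation, which recloses to the more stable trans ring. This inverts C2 only and delivers 11.

Step 3. Homodimerisation of the allylboronate may outpace cross-metathesis with the electron-poor, ortho-substituted styrene, and the allylboronate may be lost by protodeboronation during purification. The fallback avoids metathesis and installs boron last; it sets out from 2 and comes back at 4.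
- Suzuki–Miyaura coupling of 2 with (E)-3-iodoprop-2-en-1-ol (Pd(dppf)Cl2, K3PO4, THF/H2O) would give the cinnamyl alcohol F13.
- Ac2O/pyridine would give the cinnamyl acetate F14.
- Pd(dba)2 and B2pin2 in DMSO at 50 °C (allylic borylation through the π-allyl palladium complex, linear E product) would give 4, to be used crude.

**Further compounds**
F1 | step 4 | tert-butyl 2-[2-fluoro-3-methoxy-5-(methoxycarbonyl)phenyl]acetate | COC(=O)c1cc(OC)c(F)c(CC(=O)OC(C)(C)C)c1
F2 | step 4 | 2-[2-fluoro-3-methoxy-5-(methoxycarbonyl)phenyl]acetic acid | COC(=O)c1cc(OC)c(F)c(CC(=O)O)c1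
F3 | step 4 | methyl 3-{2-[(4S)-4-benzyl-2-oxo-1,3-oxazolidin-3-yl]-2-oxoethyl}-4-fluoro-5-methoxybenzoate | COC(=O)c1cc(OC)c(F)c(CC(=O)N2[C@@H](Cc3ccccc3)COC2=O)c1
F4 | step 4 | (4S)-4-benzyl-3-[(2S,3S)-3-[4-(benzyloxy)-3-methoxyphenyl]-2-[2-fluoro-3-methoxy-5-(methoxycarbonyl)phenyl]-3-hydroxypropanoyl]-1,3-oxazolidin-2-one | COC(=O)c1cc(OC)c(F)c(c1)[C@H](C(=O)N1[C@@H](Cc2ccccc2)COC1=O)[C@@H](c1ccc(OCc2ccccc2)c(OC)c1)O
F5 | step 4 | methyl 3-[(1S,2R)-1-[4-(benzyloxy)-3-methoxyphenyl]-1,3-dihydroxypropan-2-yl]-4-fluoro-5-methoxybenzoate | COC(=O)c1cc(OC)c(F)c(c1)[C@H](CO)[C@@H](c1ccc(OCc2ccccc2)c(OC)c1)O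
F6 | step 4 | methyl 3-[(1S,2R)-1-[4-(benzyloxy)-3-methoxyphenyl]-1-hydroxy-3-(trityloxy)propan-2-yl]-4-fluoro-5-methoxybenzoate | COC(=O)c1cc(OC)c(F)c(c1)[C@H](COC(c1ccccc1)(c1ccccc1)c1ccccc1)[C@@H](c1ccc(OCc2ccccc2)c(OC)c1)O
F7 | step 4 | methyl (2S,3R)-2-[4-(benzyloxy)-3-methoxyphenyl]-7-methoxy-3-[(trityloxy)methyl]-2,3-dihydro-1-benzofuran-5-carboxylate | COC(=O)c1cc(OC)c2c(c1)[C@H](COC(c1ccccc1)(c1ccccc1)c1ccccc1)[C@@H](c1ccc(OCc3ccccc3)c(OC)c1)O2
F8 | step 6 | methyl 3-[(1R,2S)-1-[4-(benzyloxy)-3-methoxyphenyl]-1-[(4,4,5,5-tetramethyl-1,3,2-dioxaborolan-2-yl)oxy]but-3-en-2-yl]-4-fluoro-5-methoxybenzoate | COC(=O)c1cc(OC)c(F)c(c1)[C@H](C=C)[C@H](c1ccc(OCc2ccccc2)c(OC)c1)OB1OC(C)(C)C(C)(C)O1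
F9 | step 6 | potassium (1R,2S)-1-[4-(benzyloxy)-3-methoxyphenyl]-2-[2-fluoro-3-methoxy-5-(methoxycarbonyl)phenyl]but-3-en-1-olate | COC(=O)c1cc(OC)c(F)c(c1)[C@H](C=C)[C@H](c1ccc(OCc2ccccc2)c(OC)c1)[O-].[K+]
F10 | step 6 | methyl (2R,3S)-2-[4-(benzyloxy)-3-methoxyphenyl]-3-ethenyl-7-methoxy-2,3-dihydro-1-benzofuran-5-carboxylate (2,3-cis) | COC(=O)c1cc(OC)c2c(c1)[C@H](C=C)[C@H](c1ccc(OCc3ccccc3)c(OC)c1)O2
F11 | step 6 | methyl (2R,3S)-2-[4-(benzyloxy)-3-methoxyphenyl]-3-formyl-7-methoxy-2,3-dihydro-1-benzofuran-5-carboxylate (2,3-cis) | COC(=O)c1cc(OC)c2c(c1)[C@H](C=O)[C@H](c1ccc(OCc3ccccc3)c(OC)c1)O2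
F12 | step 6 | methyl (2R,3R)-2-[4-(benzyloxy)-3-methoxyphenyl]-3-(hydroxymethyl)-7-methoxy-2,3-dihydro-1-benzofuran-5-carboxylate (2,3-cis) | COC(=O)c1cc(OC)c2c(c1)[C@H](CO)[C@H](c1ccc(OCc3ccccc3)c(OC)c1)O2
F13 | step 3 | methyl 4-fluoro-3-[(E)-3-hydroxyprop-1-en-1-yl]-5-methoxybenzoate | COC(=O)c1cc(OC)c(F)c(/C=C/CO)c1
F14 | step 3 | methyl 3-[(E)-3-(acetyloxy)prop-1-en-1-yl]-4-fluoro-5-methoxybenzoate | COC(=O)c1cc(OC)c(F)c(/C=C/COC(C)=O)c1
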